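**Strategy.** Everything rests on cutting two bonds: C1–CH2 of the bridgehead prenyl group and C5–C6 of ring A. What remains, ring C1–C2–C3–C4–C5–C9 with its three oxygens and the C3 acyl group, is an isobutyryl-methylphloroglucinol dearomatised at C1 and C5, and the C1 prenyl group is a 1,1-dimethylallyl ether on O9 after a [3,3] shift. The key step therefore moves that allyl group from O9 to C1 and, in the same flask, lets C5 add to the CH2 terminus (C6) of a vinyl sulfone held on C1, closing ring A and fixing both bridgeheads under a chiral base. Its precursor is the fully substituted aryl ether 14, with O2 masked as a MOM ether.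

Key step: step 10

Numbering: the bicyclo[3.3.1]nonane numbers of the target are used for the corresponding atoms of every intermediate (C1 prenyl bridgehead, C2 and C4 diketone carbons, C3 acyl-bearing carbon, C5 methyl bridgehead, C6H2, C7, C8Me2, C9 bridging ketone; O2, O4 and O9 are the oxygens on those carbons); ring A is C1–C8–C7–C6–C5–C9.

Remark on the design: a free phenoxide ortho to the sulfonylallyl arm would close a 3-sulfonylchroman by 6-endo oxa-Michael addition. O2 is therefore carried as a MOM ether, and the sulfur stays at the sulfide level until O9 has been etherified.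

Assumption: the sense of induction of the catalyst in step 10 cannot be predicted; the route is written for the squaramide pseudo-enantiomer that gives the (1R,5R) bridgeheads of 17. The C7 configuration of 17 is of no consequence (C7 becomes a carbanion in step 11) and is written as the epimer expected from exo protonation.

Step 1
Reactants: 1 2-methylbenzene-1,3,5-triol; 2 2-methylpropanoyl chloride
Product: 3 1-(2,4,6-trihydroxy-3-methylphenyl)-2-methylpropan-1-one
Conditions: AlCl3, PhNO2, 0 → 60 °C; aq HCl
Reagents that add atoms: none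
Why: Friedel–Crafts C-acylation of the strongly activated triol, whose two free ring positions are equivalent and whose first acyl group deactivates the ring against a second.

Step 2
Reactants: 4 2-methylbut-3-yn-2-ol; 5 benzenethiol
Product: 6 2-methyl-3-(phenylsulfanyl)but-3-en-2-ol
Conditions: Pd(OAc)2 (2 mol%), THF, 45 °C
Reagents that add atoms: none
Why: Pd(OAc)2-catalysed hydrothiolation of a terminal alkyne should add the thiol in the Markovnikov sense through a palladium thiolate, and the tertiary carbinol has no propargylic hydrogen through which the vinyl sulfide could isomerise.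

Step 3
Reactants: 6 2-methyl-3-(phenylsulfanyl)but-3-en-2-ol
Product: 7 [(1-bromo-3-methylbut-2-en-2-yl)sulfanyl]benzene
Conditions: PBr3 (0.4 equiv), pyridine (cat.), Et2O, −20 → 0 °C; used crude
Reagents that add atoms: phosphorus tribromide, BrP(Br)Br
Why: bromination of a tertiary allylic alcohol with allylic transposition (SN2'/SN1' through the bromophosphite) should give the primary bromide with the tetrasubstituted double bond, and any tertiary isomer left behind leads to the same ether in step 4 by attack at its CH2 terminus.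

Step 4
Reactants: 3 1-(2,4,6-trihydroxy-3-methylphenyl)-2-methylpropan-1-one; 7 [(1-bromo-3-methylbut-2-en-2-yl)sulfanyl]benzene
Product: 8 1-[2,6-dihydroxy-3-methyl-4-{[3-methyl-2-(phenylsulfanyl)but-2-en-1-yl]oxy}phenyl]-2-methylpropan-1-one
Conditions: K2CO3 (1.1 equiv), acetone, 0 °C → rt
Reagents that add atoms: none
Why: Williamson etherification should take place at O9, the most acidic hydroxyl and the only one not hydrogen-bonded to the ketone.

Step 5
Reactants: 8 1-[2,6-dihydroxy-3-methyl-4-{[3-methyl-2-(phenylsulfanyl)but-2-en-1-yl]oxy}phenyl]-2-methylpropan-1-one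
Product: 9 1-[2-hydroxy-6-(methoxymethoxy)-3-methyl-4-{[3-methyl-2-(phenylsulfanyl)but-2-en-1-yl]oxy}phenyl]-2-methylpropan-1-one
Conditions: MOMCl (1.1 equiv), iPr2NEt, CH2Cl2, 0 °C
Reagents that add atoms: chloro(methoxy)methane, COCCl
Why: mono-acetalisation of a 2,6-dihydroxyaryl ketone with an amine base stops after one hydroxyl, and O2 (next to C1–H) should react in preference to O4, which is flanked by the C5 methyl group and keeps the hydrogen bond to the ketone.

Step 6
Reactants: 9 1-[2-hydroxy-6-(methoxymethoxy)-3-methyl-4-{[3-methyl-2-(phenylsulfanyl)but-2-en-1-yl]oxy}phenyl]-2-methylpropan-1-one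
Product: 10 1-[2,4-dihydroxy-6-(methoxymethoxy)-3-methyl-5-[2-methyl-3-(phenylsulfanyl)but-3-en-2-yl]phenyl]-2-methylpropan-1-one
Conditions: PhNEt2, 160 °C
Reagents that add atoms: none
Why: aromatic ortho-Claisen rearrangement, in which only C1 can re-aromatise (C5 carries methyl, the para carbon the acyl group), so the allyl unit should arrive at C1 through its CMe2 terminus, while the basic solvent suppresses acid-induced addition of the new phenol to the vinyl sulfide.

Step 7
Reactants: 10 1-[2,4-dihydroxy-6-(methoxymethoxy)-3-methyl-5-[2-methyl-3-(phenylsulfanyl)but-3-en-2-yl]phenyl]-2-methylpropan-1-one; 11 3-chloro-3-methylbut-1-yne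
Product: 12 1-[2-hydroxy-6-(methoxymethoxy)-3-methyl-4-[(2-methylbut-3-yn-2-yl)oxy]-5-[2-methyl-3-(phenylsulfanyl)but-3-en-2-yl]phenyl]-2-methylpropan-1-one
Conditions: CuCl2·2H2O (1 mol%), DBU, MeCN, 0 °C
Reagents that add atoms: none
Why: copper-catalysed propargylic etherification through a copper allenylidene, which takes the phenoxide at its tertiary carbon; O9 is the only hydroxyl not chelated by the ketone, and the side chain is still a vinyl sulfide, which the phenoxide cannot attack.

Step 8
Reactants: 12 1-[2-hydroxy-6-(methoxymethoxy)-3-methyl-4-[(2-methylbut-3-yn-2-yl)oxy]-5-[2-methyl-3-(phenylsulfanyl)but-3-en-2-yl]phenyl]-2-methylpropan-1-one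
Product: 13 1-[2-hydroxy-6-(methoxymethoxy)-3-methyl-4-[(2-methylbut-3-yn-2-yl)oxy]-5-[2-methyl-3-(phenylsulfonyl)but-3-en-2-yl]phenyl]-2-methylpropan-1-one
Conditions: mCPBA (2.2 equiv), NaHCO3, CH2Cl2, 0 °C → rt
Reagents that add atoms: 3-chloroperoxybenzoic acid, O=C(OO)c1cccc(Cl)c1
Why: peracid oxidation of a sulfide to the sulfone is far faster than any reaction of the alkyne or of the electron-poor alkene that results, and it is placed after the last phenoxide step so that O9 never meets a vinyl sulfone.

Step 9
Reactants: 13 1-[2-hydroxy-6-(methoxymethoxy)-3-methyl-4-[(2-methylbut-3-yn-2-yl)oxy]-5-[2-methyl-3-(phenylsulfonyl)but-3-en-2-yl]phenyl]-2-methylpropan-1-one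
Product: 14 1-[2-hydroxy-6-(methoxymethoxy)-3-methyl-4-[(2-methylbut-3-en-2-yl)oxy]-5-[2-methyl-3-(phenylsulfonyl)but-3-en-2-yl]phenyl]-2-methylpropan-1-one
Conditions: H2 (1 atm), Pd/CaCO3 poisoned with Pb(OAc)2, quinoline, EtOAc, rt; product kept cold
Reagents that add atoms: none
Why: Lindlar semi-hydrogenation, in which the terminal alkyne binds the poisoned catalyst much more strongly than the 1,1-disubstituted vinyl sulfone and should be reduced alone.

Step 10
Reactants: 14 1-[2-hydroxy-6-(methoxymethoxy)-3-methyl-4-[(2-methylbut-3-en-2-yl)oxy]-5-[2-methyl-3-(phenylsulfonyl)but-3-en-2-yl]phenyl]-2-methylpropan-1-one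
Product: 17 (1R,5R,7R)-4-hydroxy-5,8,8-trimethyl-1-(3-methylbut-2-en-1-yl)-3-(2-methylpropanoyl)-7-(phenylsulfonyl)bicyclo[3.3.1]non-3-ene-2,9-dione, via dienone 15 (not isolated), via methoxymethyl enol ether 16 (not isolated)
Conditions: N-[3,5-bis(trifluoromethyl)phenyl]squaramide derived from 9-amino-9-deoxy-epi-quinidine or 9-amino-9-deoxy-epi-quinine (10 mol%, pseudo-enantiomer chosen for the configuration of 17), PhMe, 60 °C; then 1 M HCl, THF, rt
Reagents that add atoms: none
Why: Proposed new method: the quinuclidine nitrogen of the catalyst deprotonates the C4 hydroxyl, and in the resulting phenoxide the 1,1-dimethylallyl group should migrate by chair [3,3] shifts from O9 to C5 or C1 and back, since each C-allylated dienolate regains the aromatic ring on the return shift, while only the C1 isomer 15 has its nucleophilic C5 (between C4–O and C9=O) within reach of the vinyl sulfone, so that addition of C5 to C6 and protonation at C7 drain the equilibrium through this one member. The closest known reaction types are the reversible ortho-Claisen rearrangement of 2,6-disubstituted aryl allyl ethers to cyclohexa-2,4-dienones, the alkylative dearomatisation–annulation of acylphloroglucinols with 2-substituted allylic acceptors, and amine–squaramide-catalysed Michael additions of cyclic 1,3-diketones to vinyl sulfones; their coupling into a catalyst-selected funnel is the untested part. Ring A (C1–C8–C7–C6–C5–C9) closes in the 6-endo-trig mode. C1 is controlled by the catalyst, whose squaramide binds the sulfonyl oxygens and whose ammonium holds the dienolate, so that one enantiomer of 15 cyclises while the other returns to achiral 14 (dynamic kinetic resolution); C5 is dictated by C1 because the three-atom tether reaches only the ring face on which it stands, and C7 is protonated on the exo face, anti to the new bond, but is re-formed in step 11. The step needs C1 over C5 delivery and C over O attack: the C5 isomer has no cyclisation open to it, an oxygen adduct would re-expel its stabilised oxyanion from the carbanion, and the MOM ether on O2 stops the aromatic phenol next to the side chain from closing a chroman on the vinyl sulfone before the shift. Dilute acid finally hydrolyses the vinylogous ester acetal of 16 to the triketone 17.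

Step 11
Reactants: 17 (1R,5R,7R)-4-hydroxy-5,8,8-trimethyl-1-(3-methylbut-2-en-1-yl)-3-(2-methylpropanoyl)-7-(phenylsulfonyl)bicyclo[3.3.1]non-3-ene-2,9-dione; 18 1-bromo-3-methylbut-2-ene
Product: 19 (1R,5R,7R)-4-hydroxy-5,8,8-trimethyl-1,7-bis(3-methylbut-2-en-1-yl)-3-(2-methylpropanoyl)-7-(phenylsulfonyl)bicyclo[3.3.1]non-3-ene-2,9-dione (C7 prenyl exo, sulfonyl endo)
Conditions: LiN(iPr)2 (2.3 equiv), THF–DMPU, −78 °C; 18 (1.3 equiv), −78 → −40 °C; aq NH4Cl
Reagents that add atoms: none
Why: alkylation of an α-sulfonyl carbanion, in which the first equivalent of base forms the lithium triketonate (which makes the C5 enolate a poor leaving group and shields the acyl region), the second removes the exposed exo C7–H next to the sulfone, and the dianion should react at carbon on the open exo face; the C7 centre made here is not the final one.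

Step 12
Reactants: 19 (1R,5R,7R)-4-hydroxy-5,8,8-trimethyl-1,7-bis(3-methylbut-2-en-1-yl)-3-(2-methylpropanoyl)-7-(phenylsulfonyl)bicyclo[3.3.1]non-3-ene-2,9-dione
Product: 20 (1R,5R,7R)-4-hydroxy-5,8,8-trimethyl-1,7-bis(3-methylbut-2-en-1-yl)-3-(2-methylpropanoyl)bicyclo[3.3.1]non-3-ene-2,9-dione (C7 prenyl endo, on the side of the C2–C4 bridge)
Conditions: Na(Hg) (6% Na), Na2HPO4, THF–MeOH, −20 °C; aq citric acid
Reagents that add atoms: none
Why: reductive desulfonylation of the Julia type, in which electron transfer cleaves the tertiary C–S bond and the planar C7 radical or anion should take its hydrogen from the exo face, because the endo face is covered by the C2–C4 bridge, leaving the prenyl group endo (7R) while the triketone is protected as its enolate.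

**Compound list**

1 | 2-methylbenzene-1,3,5-triol | Cc1c(O)cc(O)cc1O | starting material
2 | 2-methylpropanoyl chloride | CC(C)C(=O)Cl | starting material
3 | 1-(2,4,6-trihydroxy-3-methylphenyl)-2-methylpropan-1-one | CC(C)C(=O)c1c(O)cc(O)c(C)c1O | intermediate
4 | 2-methylbut-3-yn-2-ol | CC(C)(O)C#C | starting material
5 | benzenethiol | Sc1ccccc1 | starting material
6 | 2-methyl-3-(phenylsulfanyl)but-3-en-2-ol | CC(C)(O)C(=C)Sc1ccccc1 | intermediate
7 | [(1-bromo-3-methylbut-2-en-2-yl)sulfanyl]benzene | CC(C)=C(CBr)Sc1ccccc1 | intermediate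
8 | 1-[2,6-dihydroxy-3-methyl-4-{[3-methyl-2-(phenylsulfanyl)but-2-en-1-yl]oxy}phenyl]-2-methylpropan-1-one | CC(C)C(=O)c1c(O)cc(OCC(Sc2ccccc2)=C(C)C)c(C)c1O | intermediate
9 | 1-[2-hydroxy-6-(methoxymethoxy)-3-methyl-4-{[3-methyl-2-(phenylsulfanyl)but-2-en-1-yl]oxy}phenyl]-2-methylpropan-1-one | CC(C)C(=O)c1c(OCOC)cc(OCC(Sc2ccccc2)=C(C)C)c(C)c1O | intermediate
10 | 1-[2,4-dihydroxy-6-(methoxymethoxy)-3-methyl-5-[2-methyl-3-(phenylsulfanyl)but-3-en-2-yl]phenyl]-2-methylpropan-1-one | CC(C)C(=O)c1c(OCOC)c(C(C)(C)C(=C)Sc2ccccc2)c(O)c(C)c1O | intermediate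
11 | 3-chloro-3-methylbut-1-yne | CC(C)(Cl)C#C | starting material
12 | 1-[2-hydroxy-6-(methoxymethoxy)-3-methyl-4-[(2-methylbut-3-yn-2-yl)oxy]-5-[2-methyl-3-(phenylsulfanyl)but-3-en-2-yl]phenyl]-2-methylpropan-1-one | CC(C)C(=O)c1c(OCOC)c(C(C)(C)C(=C)Sc2ccccc2)c(OC(C)(C)C#C)c(C)c1O | intermediate
13 | 1-[2-hydroxy-6-(methoxymethoxy)-3-methyl-4-[(2-methylbut-3-yn-2-yl)oxy]-5-[2-methyl-3-(phenylsulfonyl)but-3-en-2-yl]phenyl]-2-methylpropan-1-one | CC(C)C(=O)c1c(OCOC)c(C(C)(C)C(=C)S(=O)(=O)c2ccccc2)c(OC(C)(C)C#C)c(C)c1O | intermediate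
14 | 1-[2-hydroxy-6-(methoxymethoxy)-3-methyl-4-[(2-methylbut-3-en-2-yl)oxy]-5-[2-methyl-3-(phenylsulfonyl)but-3-en-2-yl]phenyl]-2-methylpropan-1-one (precursor of the key step) | CC(C)C(=O)c1c(OCOC)c(C(C)(C)C(=C)S(=O)(=O)c2ccccc2)c(OC(C)(C)C=C)c(C)c1O | intermediate
15 | (6S)-3-hydroxy-5-(methoxymethoxy)-2-methyl-6-(3-methylbut-2-en-1-yl)-4-(2-methylpropanoyl)-6-[2-methyl-3-(phenylsulfonyl)but-3-en-2-yl]cyclohexa-2,4-dien-1-one (formed in the flask in step 10, not isolated) | CC(C)C(=O)C1=C(OCOC)[C@](CC=C(C)C)(C(C)(C)C(=C)S(=O)(=O)c2ccccc2)C(=O)C(C)=C1O | intermediate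
16 | (1S,5S,7R)-2-(methoxymethoxy)-5,8,8-trimethyl-1-(3-methylbut-2-en-1-yl)-3-(2-methylpropanoyl)-7-(phenylsulfonyl)bicyclo[3.3.1]non-2-ene-4,9-dione (formed in the flask in step 10, not isolated; same spatial arrangement as 17) | O=S(=O)(c1ccccc1)[C@@H]1C[C@@]2(C)C(=O)[C@](CC=C(C)C)(C(OCOC)=C(C(=O)C(C)C)C2=O)C1(C)C | intermediate
17 | (1R,5R,7R)-4-hydroxy-5,8,8-trimethyl-1-(3-methylbut-2-en-1-yl)-3-(2-methylpropanoyl)-7-(phenylsulfonyl)bicyclo[3.3.1]non-3-ene-2,9-dione (product of the key step) | O=S(=O)(c1ccccc1)[C@@H]1C[C@@]2(C)C(=O)[C@](CC=C(C)C)(C(=O)C(C(=O)C(C)C)=C2O)C1(C)C | intermediate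
18 | 1-bromo-3-methylbut-2-ene | CC(C)=CCBr | starting material
19 | (1R,5R,7R)-4-hydroxy-5,8,8-trimethyl-1,7-bis(3-methylbut-2-en-1-yl)-3-(2-methylpropanoyl)-7-(phenylsulfonyl)bicyclo[3.3.1]non-3-ene-2,9-dione | CC(C)=CC[C@@]1(S(=O)(=O)c3ccccc3)C[C@@]2(C)C(=O)[C@](CC=C(C)C)(C(=O)C(C(=O)C(C)C)=C2O)C1(C)C | intermediate
20 | (1R,5R,7R)-4-hydroxy-5,8,8-trimethyl-1,7-bis(3-methylbut-2-en-1-yl)-3-(2-methylpropanoyl)bicyclo[3.3.1]non-3-ene-2,9-dione | CC(C)=CC[C@@H]1C[C@@]2(C)C(=O)[C@](CC=C(C)C)(C(=O)C(C(=O)C(C)C)=C2O)C1(C)C | target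

Total step count: 12.
Longest linear sequence: 11 steps (steps 2 to 12, from 4 and 5 to 20).

**Steps most likely to fail**

1. Step 10 (the proposed new method). The allyl group may be delivered to the less hindered C5 without returning, or the two enantiomeric C1 dienolates may not interconvert through 14 faster than they cyclise, so that regiochemistry or enantiomeric purity is lost. The fallback replaces the Claisen delivery by a known alkylative dearomatisation–annulation followed by resolution; it sets out from 3 and 6 and comes back at 17. C-Prenylation of 3 with 18 in aqueous KOH at 0 °C should give 1-[2,4,6-trihydroxy-3-methyl-5-(3-methylbut-2-en-1-yl)phenyl]-2-methylpropan-1-one F1. Oxidation of 6 with mCPBA should give 2-methyl-3-(phenylsulfonyl)but-3-en-2-ol F2, and PBr3 should convert this with allylic transposition into [(1-bromo-3-methylbut-2-en-2-yl)sulfonyl]benzene F3. Treatment of F1 and F3 with LiN(SiMe3)2 in THF should alkylate the methyl-bearing C5 at the CH2Br carbon and then close ring A by Michael addition of the prenyl-bearing C1 to the CMe2 terminus of the vinyl sulfone, giving racemic 17 F4, which is resolved by preparative chromatography on a chiral stationary phase to return 17.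

2. Step 7. Attack of the doubly ortho-substituted phenoxide on the tertiary carbon of the copper allenylidene may be too slow, so that etherification of the chelated O4 hydroxyl or decay of the chloroalkyne takes over. The fallback sets out from 10 and comes back at 14, so that steps 8 and 9 fall away. Decarboxylative allylic etherification with tert-butyl 2-methylbut-3-en-2-yl carbonate and Pd(PPh3)4 in THF at 0 °C, in which the π-(1,1-dimethylallyl)palladium phenoxide ion pair collapses at the tertiary terminus, should give 1-[2-hydroxy-6-(methoxymethoxy)-3-methyl-4-[(2-methylbut-3-en-2-yl)oxy]-5-[2-methyl-3-(phenylsulfanyl)but-3-en-2-yl]phenyl]-2-methylpropan-1-one F5, and S-oxidation of F5 with mCPBA (NaHCO3, CH2Cl2, 0 °C) should give 14 directly.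

3. Step 11. C-Alkylation of the crowded C7 carbanion by the γ,γ-disubstituted bromide may be slow, leaving time for proton transfer from the isobutyryl group, O-prenylation of the triketonate, or retro-Michael opening of ring A. The fallback sets out from 17 and comes back at 19. The same dianion is quenched with the smaller and faster 3-bromoprop-1-ene to give (1R,5R,7R)-4-hydroxy-5,8,8-trimethyl-1-(3-methylbut-2-en-1-yl)-3-(2-methylpropanoyl)-7-(phenylsulfonyl)-7-(prop-2-en-1-yl)bicyclo[3.3.1]non-3-ene-2,9-dione F6, and cross-metathesis of F6 with 2-methylbut-2-ene (second-generation Grubbs catalyst, RuCl2(=CHPh)(PCy3)(H2IMes), CH2Cl2, 40 °C) should turn the allyl group into the prenyl group of 19.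

Further compounds
F1 | step 10 | 1-[2,4,6-trihydroxy-3-methyl-5-(3-methylbut-2-en-1-yl)phenyl]-2-methylpropan-1-one | CC(C)C(=O)c1c(O)c(C)c(O)c(CC=C(C)C)c1O
F2 | step 10 | 2-methyl-3-(phenylsulfonyl)but-3-en-2-ol | CC(C)(O)C(=C)S(=O)(=O)c1ccccc1
F3 | step 10 | [(1-bromo-3-methylbut-2-en-2-yl)sulfonyl]benzene | CC(C)=C(CBr)S(=O)(=O)c1ccccc1
F4 | step 10 | racemic 17, rac-(1R,5R,7R)-4-hydroxy-5,8,8-trimethyl-1-(3-methylbut-2-en-1-yl)-3-(2-methylpropanoyl)-7-(phenylsulfonyl)bicyclo[3.3.1]non-3-ene-2,9-dione | O=S(=O)(c1ccccc1)C1CC2(C)C(=O)C(CC=C(C)C)(C(=O)C(C(=O)C(C)C)=C2O)C1(C)C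
F5 | step 7 | 1-[2-hydroxy-6-(methoxymethoxy)-3-methyl-4-[(2-methylbut-3-en-2-yl)oxy]-5-[2-methyl-3-(phenylsulfanyl)but-3-en-2-yl]phenyl]-2-methylpropan-1-one | CC(C)C(=O)c1c(OCOC)c(C(C)(C)C(=C)Sc2ccccc2)c(OC(C)(C)C=C)c(C)c1O
F6 | step 11 | (1R,5R,7R)-4-hydroxy-5,8,8-trimethyl-1-(3-methylbut-2-en-1-yl)-3-(2-methylpropanoyl)-7-(phenylsulfonyl)-7-(prop-2-en-1-yl)bicyclo[3.3.1]non-3-ene-2,9-dione | C=CC[C@@]1(S(=O)(=O)c3ccccc3)C[C@@]2(C)C(=O)[C@](CC=C(C)C)(C(=O)C(C(=O)C(C)C)=C2O)C1(C)C
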